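The numbers in the tables are calculated for substances that don't exist, noise included.

The product is length: E divided by the chains begun. So I follow one unit of L and ask its chance of standing in a chain at the end, then share those units among the chains.

in all of them: G 2.5 mol%
- Monday's: L 0.14 M; the very flask that is asked about, followed so far
- Tuesday's: L 0.070 M; run made earlier
- flask: L 0.14 M; time 5.0 h

| run | time / h | E / % | L / % |
|---|---|---|---|
| Monday's | 0.417 | 15 | 81 |
| Monday's | 0.833 | 32 | 69 |
| Monday's | 1.33 | 40 | 55 |
| Monday's | 1.50 | 45 | 52 |
| Monday's | 2.00 | 52 | 49 |
| Monday's | 2.50 | 53 | 45 |
| Tuesday's | 0.417 | 2 | 100 |
| Tuesday's | 0.667 | 3 | 97 |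
| Tuesday's | 1.00 | 8 | 96 |
| Tuesday's | 2.00 | 8 | 88 |
| Tuesday's | 3.00 | 10 | 93 |
| Tuesday's | 5.00 | 8 | 89 |

(each reading ± 2 percentage points)

- whether the average number of monomer units in a chain (chains begun, living or dead) reaches 10 by 5.0 h (no / yes)
- average number of monomer units in a chain (chains begun, living or dead) at 5.0 h

- the average divides the monomer in chains by the number of chains begun, living and dead together
- the earlier runs do not show the number of chains; that part of a forecast is a guess

The readings make a short ladder of times. On the lowest rung chains begin: Monday's run of this flask already reads E 15% at 0.417 h, and I see no lag. On the next rung L falls and flattens in the same run, reading 45% at 2.50 h. The top rung is the asked 5.0 h, twice the time of that last reading, so I take this flask to be sitting on its level by then.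

That level is a concentration. Monday's last L reading gives 0.0630 M, and Tuesday's last L reading, on the smaller charge, gives about the same at 0.0623 M. I call this the standing monomer, the equilibrium monomer concentration: the L that the readings show out of chains at both charges. At the fork, a unit of L in this flask ends in a chain with chance one minus standing monomer over charge, 55.0%. The chain count is a guess, one chain per G, so I divide that chance by the loading and get a length of 22.0, longer than the wanted 10.

The forecast answers yes with a length of 22, holding that “The same residual monomer at both charges points to a monomer–polymer equilibrium, not a dying catalyst.”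

The flask gives yes and a length of 22.2.

    L + G → D + E (k = 0.626 /M/min)
    L + D → E + D, rate k2*[D]*[L] (k = 6.25 /M/min)
    E + D → L + D, rate k3*[D] as long as [E] is above zero (k = 0.392 /min)
    G + E → Q (k = 0.0579 /M/min)

In this flask L + G → D + E had 91% of its turnover up to 5.0 h behind it by 0.500 h, with G then at 9.01% of its charge, while L + D → E + D ran against its reverse E + D → L + D, with E at 52.6% by 2.50 h. The length in this flask passed 10 at 0.567 h, and at 5.00 h E stands at 55.1%, made 1.00 times as fast as it is used up, each step taken net. In Tuesday's run the same standing monomer gives a chance of 10.0%, and the last E reading there is 8% at 5.00 h.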